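It is easy to take a target that falls with time for an intermediate on its own clock, and then more partner seems to mean more target at every time.

| flask | substrate | partner | precatalyst | remark | time |
|---|---|---|---|---|---|
| teal | 0.0020 M | 1.1 equiv | 7.7 mol% | run made earlier |  |
| red | 0.0020 M | 2.2 equiv | 7.7 mol% | run made earlier |  |
| green | 0.0020 M | 2.3 equiv | 7.7 mol% | run made earlier |  |
| cedar | 0.0020 M | 1.50 equiv | 7.7 mol% |  | 5.0 min |
| ash | 0.0020 M | 3.00 equiv | 7.7 mol% |  | 5.0 min |

- teal (time / min: target / %, substrate / %): 0.667: 14.9, 58.8; 1.33: 9.5, 49.4; 2.00: 7.1, 43.0; 3.00: 6.5, 35.5; 4.00: 1.8, 31.5
- red (time / min: target / %, substrate / %): 0.667: 20.9, 37.5; 1.33: 13.5, 25.4; 2.00: 10.1, 18.4; 3.00: 3.6, 11.8; 4.00: 4.4, 8.3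
- green (time / min: target / %, substrate / %): 0.667: 21.4, 35.1; 1.33: 14.4, 24.1; 2.00: 8.9, 18.5; 3.00: 6.6, 9.0; 4.00: 4.7, 6.6

(readings scatter by 1 percentage point)



- which of the two there is more of at the end, cedar (isomer of the product / target)
- which of the two there is more of at the end, ash (isomer of the product / target)
- how much target is there at the end, in percent of the substrate charged: cedar
- how much target is there at the end, in percent of the substrate charged: ash

Two of us read these runs differently. The first calls the target a passing intermediate. At the first reading red holds 20.9% against 14.9% in teal, so on this view more partner means more target. Red's decay from its first reading to its last, carried on to 5.0 min, puts ash near 2.76%, with cedar, charged with less partner, lower.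

The second divides target by substrate and by free partner in equivalents, free partner being the charge less the substrate consumed. At 2.00 min this reads 0.312 in teal, 0.397 in red and 0.324 in green. Target over substrate, with free partner left out of the division, reads 0.165 in teal and 0.549 in red. The mean, 0.344, of target over substrate times free partner is the holding ratio, a reading that carries the scatter of these runs; the balance it assumes is what is usually called a pre-equilibrium. Late in a run, with free partner taken as the charge less one equivalent, target should then be a slice of the remaining substrate, about 0.172 of it in cedar and 0.688 in ash. But substrate falls faster with more partner: at 4.00 min red keeps 8.3%, teal 31.5%. So ash should end below cedar.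

The forecast takes this side, “fast reversible formation of the target from substrate and partner”. It gives 2.7% for cedar and 1.7% for ash, with isomer of the product ahead in both.

The flasks give 2.89% in cedar and 1.92% in ash, with isomer of the product ahead at 83.1% and 95.2%. Ash stands below the first view's 2.76%. That view keeps the early readings, where red stands above teal; by 2.50 min ash holds 6.60% and cedar 6.97%.

    substrate + partner ⇌ isomer of the product (K = 13000 M⁻¹, k = 5.10 M⁻¹ s⁻¹)
    precatalyst → catalyst (k = 0.00490 s⁻¹)
    substrate + partner ⇌ target (K = 150 M⁻¹, k = 8.30 M⁻¹ s⁻¹)
    target + catalyst ⇌ isomer of the product + catalyst, rate k4*[catalyst]*[target] forward; the back reaction follows from the equilibrium constant (k = 10.0 M⁻¹ s⁻¹)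

At the end the holding ratio reads 0.322 in cedar and 0.329 in ash, and the step from target to isomer of the product makes no difference to cedar's target at the end. The neighbour flask is cedar with 0.380 equiv of partner. At 5.00 min it keeps 15.1% of its partner, so 0.0573 equivalents are free, and with 67.7% substrate the holding ratio gives 1.34% target; the flask holds 1.25%.

(The numbers in the tables were computed with constants of no real substance, and the scatter is random.)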